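The furofuran is a 2,6-diaryl-3,7-dioxabicyclo[3.3.0]octane (ring fusion C1/C5, aryl-bearing C2/C6, O3/O7, methylenes C4/C8). The plan cuts the C1–C5 and C6–O7 bonds: reductive homolysis of a C1–C8 oxirane puts a radical on C1, placed to close a five-membered ring onto C5 of a C5=C6 styrene, and leaves O7 on C8 within reach of benzylic C6. One operation (Cp2TiCl, then iodine) closes ring one (C1–C2–O3–C4–C5) by radical addition and ring two (C1–C5–C6–O7–C8) by benzylic C–O bond formation, setting C1, C5 and C6 from C2. The precursor is an enantioenriched epoxy cinnamyl ether: an aryl carbinol carbon (C2) bearing the oxirane and an O-(E)-3,4,5-trimethoxycinnamyl group, the phenol masked as a triisopropylsilyl ether.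

Key step: step 7

Remark a: the phenol is carried as a triisopropylsilyl ether, not a smaller silyl ether, because step 6 exposes it to a sodium alkoxide; fluoride still removes it in step 8.
Remark b: the kinetic resolution delivers the erythro epoxy alcohol, so 5 and 10 carry an (S)-oxirane carbon next to the (R)-carbinol carbon. That oxirane carbon becomes a planar radical in step 7, so its configuration has no bearing on 13.
Remark c: in the SMILES of titanium species the cyclopentadienyl ligands are drawn as σ-bonded C5H5 rings.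

**Route**

Step 1
Reactants: 1 3-hydroxy-4,5-dimethoxybenzaldehyde
Product: 2 3,4-dimethoxy-5-[(triisopropylsilyl)oxy]benzaldehyde
Conditions: TIPSCl, imidazole, DMF, rt
Reagents that add atoms: triisopropylsilyl chloride, CC(C)[Si](Cl)(C(C)C)C(C)C
Why: Silyl ether formation from a phenol, a trialkylsilyl chloride and imidazole is routine, and the bulky triisopropylsilyl group should withstand the Grignard reagent and the sodium alkoxide of step 6 yet leave with fluoride.

Step 2
Reactants: 2 3,4-dimethoxy-5-[(triisopropylsilyl)oxy]benzaldehyde; 3 vinylmagnesium bromide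
Product: 4 rac-1-{3,4-dimethoxy-5-[(triisopropylsilyl)oxy]phenyl}prop-2-en-1-ol
Conditions: THF, −78 to 0 °C; then aq NH4Cl
Reagents that add atoms: none
Why: Grignard 1,2-addition to a non-enolisable aryl aldehyde gives the allylic alcohol cleanly; the carbinol centre is formed racemic on purpose and is resolved in step 3.

Step 3
Reactants: 4 rac-1-{3,4-dimethoxy-5-[(triisopropylsilyl)oxy]phenyl}prop-2-en-1-ol
Product: 5 (R)-{3,4-dimethoxy-5-[(triisopropylsilyl)oxy]phenyl}[(2S)-oxiran-2-yl]methanol (erythro)
Conditions: Ti(OiPr)4 (20 mol %), D-(−)-DIPT (30 mol %), t-BuOOH (0.45 equiv), 4 Å MS, CH2Cl2, −20 °C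
Reagents that add atoms: tert-butyl hydroperoxide, CC(C)(C)OO
Why: Sharpless kinetic resolution (titanium–tartrate asymmetric epoxidation of a racemic secondary allylic alcohol): the D-(−)-tartrate catalyst should epoxidise the (S)-enantiomer of 4 much faster than the (R)-enantiomer, which fixes the carbinol centre C2 (R in 5 after the change in substituent priorities), and the tartrate-dictated alkene face gives the erythro (S)-oxirane carbon in that matched enantiomer; the unreacted (R)-enantiomer of 4 is separated by chromatography.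

Step 4
Reactants: 6 (E)-3,4,5-trimethoxycinnamic acid
Product: 8 (E)-3-(3,4,5-trimethoxyphenyl)prop-2-en-1-ol, via mixed carbonic anhydride 7 (not isolated)
Conditions: ClCO2Et, Et3N, THF, −10 °C; then NaBH4, H2O/THF, 0 °C
Reagents that add atoms: ethyl chloroformate, CCOC(=O)Cl
Why: Activation of the acid as mixed carbonic anhydride 7 followed by borohydride reduction is a standard chemoselective 1,2-reduction of cinnamic acids to cinnamyl alcohols that leaves the E alkene untouched; the chloroformate-derived atoms sit only in 7 and leave as carbon dioxide and ethanol.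

Step 5
Reactants: 8 (E)-3-(3,4,5-trimethoxyphenyl)prop-2-en-1-ol
Product: 9 (E)-5-(3-bromoprop-1-en-1-yl)-1,2,3-trimethoxybenzene (3,4,5-trimethoxycinnamyl bromide)
Conditions: PBr3 (0.4 equiv), Et2O, 0 °C; used crude at once
Reagents that add atoms: phosphorus tribromide, BrP(Br)Br
Why: Bromination of a primary allylic alcohol through its phosphite ester is standard for cinnamyl alcohols and keeps the E geometry; the electron-rich bromide is not stored or chromatographed.

Step 6
Reactants: 5 (R)-{3,4-dimethoxy-5-[(triisopropylsilyl)oxy]phenyl}[(2S)-oxiran-2-yl]methanol; 9 (E)-5-(3-bromoprop-1-en-1-yl)-1,2,3-trimethoxybenzene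
Product: 10 (2S)-2-[(R)-{3,4-dimethoxy-5-[(triisopropylsilyl)oxy]phenyl}{[(E)-3-(3,4,5-trimethoxyphenyl)prop-2-en-1-yl]oxy}methyl]oxirane
Conditions: NaH, THF, 0 °C; then 9, Bu4NI (10 mol %), 0 °C to rt
Reagents that add atoms: none
Why: Williamson ether synthesis: the sodium alkoxide of 5 should displace the primary allylic bromide (SN2, helped by iodide catalysis) at 0 °C faster than it can rearrange by epoxide migration in an aprotic solvent, and neither stereocentre is touched.

Step 7
Reactants: 10 (2S)-2-[(R)-{3,4-dimethoxy-5-[(triisopropylsilyl)oxy]phenyl}{[(E)-3-(3,4,5-trimethoxyphenyl)prop-2-en-1-yl]oxy}methyl]oxirane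
Product: 13 (1S,3aR,4S,6aR)-1-{3,4-dimethoxy-5-[(triisopropylsilyl)oxy]phenyl}-4-(3,4,5-trimethoxyphenyl)tetrahydro-1H,3H-furo[3,4-c]furan, via bis-titanated tetrahydrofuran 11 (not isolated), via benzylic iodide titanium alkoxide 12 (not isolated)
Conditions: Cp2TiCl2 (2.5 equiv), Zn dust, THF, rt (green Cp2TiCl, decanted from zinc); added slowly to 10 in THF, rt; then I2 (1.5 equiv), rt to 60 °C
Reagents that add atoms: titanocene dichloride Cp2TiCl2, Cl[Ti](Cl)(C1C=CC=C1)C1C=CC=C1; iodine, II
Why: Cp2TiCl transfers one electron to the oxirane and cleaves the C1–O7 bond to give the more substituted C1 radical with O7 held on C8 as a tetravalent-titanium alkoxide; this radical adds 5-exo-trig to C5 of the (E)-styrene (ring one, C1–C2–O3–C4–C5) and a second Cp2TiCl caps the resulting benzylic C6 radical to give 11. Iodine converts the C6–Ti bond into a benzylic iodide (12) that the electron-rich trimethoxyphenyl ring helps to ionise, and the O7 titanium alkoxide closes ring two (C1–C5–C6–O7–C8) by 5-exo-tet substitution at C6, so that all titanium and iodine leave as Cp2Ti(Cl)I and none remains in 13. The closest known reaction type is the titanocene-mediated reductive epoxide-opening radical cyclisation of epoxy allyl ethers with iodine work-up, an established entry to furofuran lignans. C1 is planar in the radical, so its configuration in 10 is irrelevant; in the chair-like 5-exo transition state the C2 aryl group sits pseudo-equatorial and ends trans to the new C5–C6 arm while the C8 arm on the radical carbon ends cis to it (C1 R, C5 R), the only arrangement from which a cis-fused bicycle can close. C6 (S) is set in the ionic closure, the aryl group taking the convex exo face of the cis-fused bicycle. The step needs homolysis at C1 and not C8 (secondary versus primary radical), 5-exo over 6-endo closure (attack at C5 leaves the benzylic radical) and no premature reduction of the C1 radical, which the fast cyclisation and slow addition of the reagent to the substrate should secure.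

Step 8
Reactants: 13 (1S,3aR,4S,6aR)-1-{3,4-dimethoxy-5-[(triisopropylsilyl)oxy]phenyl}-4-(3,4,5-trimethoxyphenyl)tetrahydro-1H,3H-furo[3,4-c]furan
Product: 14 2,3-dimethoxy-5-[(1S,3aR,4S,6aR)-4-(3,4,5-trimethoxyphenyl)tetrahydro-1H,3H-furo[3,4-c]furan-1-yl]phenol (target)
Conditions: TBAF, AcOH, THF, 0 °C
Reagents that add atoms: none
Why: Fluoride-mediated cleavage of an aryl silyl ether (Si–F bond formation), buffered with acetic acid, should free the phenol without touching the two benzylic ether centres or any of the four stereocentres.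

**Compound list**

1 | 3-hydroxy-4,5-dimethoxybenzaldehyde | COc1cc(C=O)cc(O)c1OC | starting material
2 | 3,4-dimethoxy-5-[(triisopropylsilyl)oxy]benzaldehyde | COc1cc(C=O)cc(O[Si](C(C)C)(C(C)C)C(C)C)c1OC | intermediate
3 | vinylmagnesium bromide | C=C[Mg]Br | starting material
4 | rac-1-{3,4-dimethoxy-5-[(triisopropylsilyl)oxy]phenyl}prop-2-en-1-ol | COc1cc(C(O)C=C)cc(O[Si](C(C)C)(C(C)C)C(C)C)c1OC | intermediate
5 | (R)-{3,4-dimethoxy-5-[(triisopropylsilyl)oxy]phenyl}[(2S)-oxiran-2-yl]methanol (erythro) | COc1cc(cc(O[Si](C(C)C)(C(C)C)C(C)C)c1OC)[C@@H](O)[C@@H]1CO1 | intermediate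
6 | (E)-3,4,5-trimethoxycinnamic acid | COc1cc(/C=C/C(=O)O)cc(OC)c1OC | starting material
7 | (E)-3-(3,4,5-trimethoxyphenyl)acrylic ethyl carbonic anhydride (not isolated) | CCOC(=O)OC(=O)/C=C/c1cc(OC)c(OC)c(OC)c1 | intermediate
8 | (E)-3-(3,4,5-trimethoxyphenyl)prop-2-en-1-ol | COc1cc(/C=C/CO)cc(OC)c1OC | intermediate
9 | (E)-5-(3-bromoprop-1-en-1-yl)-1,2,3-trimethoxybenzene | COc1cc(/C=C/CBr)cc(OC)c1OC | intermediate
10 | (2S)-2-[(R)-{3,4-dimethoxy-5-[(triisopropylsilyl)oxy]phenyl}{[(E)-3-(3,4,5-trimethoxyphenyl)prop-2-en-1-yl]oxy}methyl]oxirane | COc1cc(cc(O[Si](C(C)C)(C(C)C)C(C)C)c1OC)[C@@H](OC/C=C/c1cc(OC)c(OC)c(OC)c1)[C@@H]1CO1 | intermediate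
11 | bis-titanated tetrahydrofuran: ring one closed (2-aryl and 3-CH2O arm trans, 3-CH2O arm and 4-benzylic arm cis), C6–TiCp2Cl (C6 configuration open), C8–O–TiCp2Cl (not isolated) | COc1cc(cc(O[Si](C(C)C)(C(C)C)C(C)C)c1OC)[C@H]2OC[C@H](C(c3cc(OC)c(OC)c(OC)c3)[Ti](Cl)(C3C=CC=C3)C3C=CC=C3)[C@@H]2CO[Ti](Cl)(C2C=CC=C2)C2C=CC=C2 | intermediate
12 | benzylic C6 iodide of the same tetrahydrofuran with C8–O–TiCp2Cl (C6 configuration open; not isolated) | COc1cc(cc(O[Si](C(C)C)(C(C)C)C(C)C)c1OC)[C@H]2OC[C@H](C(I)c3cc(OC)c(OC)c(OC)c3)[C@@H]2CO[Ti](Cl)(C2C=CC=C2)C2C=CC=C2 | intermediate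
13 | (1S,3aR,4S,6aR)-1-{3,4-dimethoxy-5-[(triisopropylsilyl)oxy]phenyl}-4-(3,4,5-trimethoxyphenyl)tetrahydro-1H,3H-furo[3,4-c]furan | COc1cc(cc(O[Si](C(C)C)(C(C)C)C(C)C)c1OC)[C@H]2OC[C@H]3[C@@H]2CO[C@@H]3c1cc(OC)c(OC)c(OC)c1 | intermediate
14 | 2,3-dimethoxy-5-[(1S,3aR,4S,6aR)-4-(3,4,5-trimethoxyphenyl)tetrahydro-1H,3H-furo[3,4-c]furan-1-yl]phenol | COc1cc([C@H]2OC[C@H]3[C@@H]2CO[C@@H]3c2cc(OC)c(OC)c(OC)c2)cc(O)c1OC | target

**Count and risks**

Total step count: 8. Longest linear sequence: 6 steps (steps 1, 2, 3, 6, 7, 8); the cinnamyl arm (steps 4 and 5) joins at step 6.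

Steps most likely to fail:

Step 7. The benzylic C6 position may be protonated or pick up a hydrogen atom before iodine acts, so that ring two never closes, or the benzylic capture may lose face control. The fallback sets out from 10 and comes back at 13. The Cp2TiCl cyclisation is ended on purpose with aqueous acid (Cp2TiCl from Cp2TiCl2 and Zn, THF, rt; then dilute aq HCl). This should give [(2S,3R,4R)-2-{3,4-dimethoxy-5-[(triisopropylsilyl)oxy]phenyl}-4-(3,4,5-trimethoxybenzyl)tetrahydrofuran-3-yl]methanol F1 as an isolable monocyclic alcohol. The primary alcohol of F1 is then converted into an alkoxy radical under hypoiodite conditions (PhI(OAc)2, I2, cyclohexane/CH2Cl2, visible light, rt, short reaction time to limit iodination of the aryl rings). The cis arrangement of the C8 and C6 arms places a benzylic C6 hydrogen next to O7, so 1,5-hydrogen transfer from C6 followed by oxidative C6–O7 closure (remote-functionalisation ether synthesis) should deliver 13, again with the aryl group on the convex face.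

Step 3. Epoxidation of the monosubstituted alkene may be slow and poorly discriminating, which erodes the enantiomeric purity at C2, or the Lewis acid may open the benzylic epoxy alcohol. The fallback sets out from 4 and comes back at 5. A lipase-catalysed kinetic resolution by acylation (immobilised Candida antarctica lipase B, vinyl acetate, MTBE, rt) should acetylate the (R)-enantiomer to (R)-1-{3,4-dimethoxy-5-[(triisopropylsilyl)oxy]phenyl}prop-2-en-1-yl acetate F3 and leave (S)-1-{3,4-dimethoxy-5-[(triisopropylsilyl)oxy]phenyl}prop-2-en-1-ol F2 unchanged. After chromatographic separation from F3 the alcohol F2 is epoxidised in the matched sense (Ti(OiPr)4, D-(−)-DIPT, t-BuOOH, 4 Å MS, CH2Cl2, −20 °C), now a plain hydroxyl-directed diastereoselective epoxidation, to give 5.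

Step 6. The alkoxide may undergo epoxide migration, the electron-rich bromide may ionise or be attacked at its benzylic end, or the silyl group may transfer from the aryl ether to the alkoxide. The fallback sets out from 5 and 8 and comes back at 10. Alcohol 8 is acetylated (Ac2O, pyridine, rt) to (E)-3-(3,4,5-trimethoxyphenyl)prop-2-en-1-yl acetate F4 in place of the bromide. The acetate F4 is coupled with the zinc alkoxide of 5 (Et2Zn, 0.5 equiv) under catalysis by Pd(OAc)2 and 2-(di-tert-butylphosphino)biphenyl in THF at rt (allylic etherification through a π-allylpalladium intermediate). It should give the linear (E)-ether 10 without a free sodium alkoxide and without the bromide.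

**Further compounds**

F1 | step 7 | [(2S,3R,4R)-2-{3,4-dimethoxy-5-[(triisopropylsilyl)oxy]phenyl}-4-(3,4,5-trimethoxybenzyl)tetrahydrofuran-3-yl]methanol | COc1cc(cc(O[Si](C(C)C)(C(C)C)C(C)C)c1OC)[C@H]2OC[C@H](Cc3cc(OC)c(OC)c(OC)c3)[C@@H]2CO
F2 | step 3 | (S)-1-{3,4-dimethoxy-5-[(triisopropylsilyl)oxy]phenyl}prop-2-en-1-ol | COc1cc(cc(O[Si](C(C)C)(C(C)C)C(C)C)c1OC)[C@@H](O)C=C
F3 | step 3 | (R)-1-{3,4-dimethoxy-5-[(triisopropylsilyl)oxy]phenyl}prop-2-en-1-yl acetate | COc1cc(cc(O[Si](C(C)C)(C(C)C)C(C)C)c1OC)[C@H](OC(C)=O)C=C
F4 | step 6 | (E)-3-(3,4,5-trimethoxyphenyl)prop-2-en-1-yl acetate | COc1cc(/C=C/COC(C)=O)cc(OC)c1OC
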